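## Retrosynthetic overview

1. The two pyrrole amides are made last: target 21 ⇒ diamine 19 + 2 × 2-(trichloroacetyl)pyrrole 20; the amines come from azides.
2. The two 2-aminoimidazole rings (the last rings formed) ⇒ bis(α-aminoketone) 15 + cyanamide 16.
3. Key C–C bonds (future imidazole C4–C5): two-fold intermolecular crossed Claisen acylation of the glycine imine ester enolate of 11 by diacid chloride 10, then decarboxylation.
4. All-trans core 8 ⇒ cis,trans,cis diazide diester 7 by ester-enolate epimerisation; the azidomethyl arms come from the acid groups of hemiester 2 through the temporary bis-lactone 4 (rings formed in step 2, opened in step 3).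
5. The cyclobutane ring is bought in dianhydride 1; absolute configuration comes from an alkaloid-mediated double desymmetrising methanolysis of 1.

Assumption: quinidine opens each anhydride ring of 1 with the sense it shows for cis-cyclobutane-1,2-dicarboxylic anhydride (recalled, not verified, as giving the (1R,2S)-2-(methoxycarbonyl)cyclobutane-1-carboxylic acid); if the sense is opposite, quinine replaces quinidine and nothing else changes.

Handling note: the low-molecular-weight diazides 7–10 are kept in solution, on small scale, behind a shield.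

## Route

Step 1
Reactants: 1 cis,trans,cis-cyclobutane-1,2,3,4-tetracarboxylic dianhydride
Product: 2 (1R,2R,3R,4R)-3,4-bis(methoxycarbonyl)cyclobutane-1,2-dicarboxylic acid (cis,trans,cis: the two acids trans; each ester cis to its neighbouring acid)
Conditions: quinidine (2.2 equiv), MeOH (6 equiv), PhMe, −55 °C, 96 h; 2 M HCl wash (quinidine recovered)
Reagents that add atoms: methanol, CO
Why: Alkaloid-mediated desymmetrising methanolysis of a meso anhydride, done on both rings of centrosymmetric 1: the same-sense carbonyl is opened in each ring, so the esters land on vicinal trans carbons and the two acid-bearing stereocentres (the future CH2N carbons) are fixed, while a wrong-sense opening gives the achiral 1,3-diester instead of the enantiomer and so raises ee.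

Step 2
Reactants: 2 (1R,2R,3R,4R)-3,4-bis(methoxycarbonyl)cyclobutane-1,2-dicarboxylic acid
Product: 4 (1R,2R,6R,7R)-4,9-dioxatricyclo[5.3.0.0^2,6]decane-3,10-dione (C2-symmetric bis-γ-lactone), via diol diester 3 (not isolated)
Conditions: BH3·SMe2 (4 equiv), THF, 0 °C → rt; MeOH quench; TsOH (cat.), PhMe, 60 °C; recrystallise
Reagents that add atoms: none
Why: Chemoselective borane reduction of the acids beside the esters, then lactonisation of each CH2OH onto its cis ester; no stereocentre is touched and recrystallisation removes the meso by-product of step 1.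

Step 3
Reactants: 4 bis-γ-lactone
Product: 6 dimethyl (1S,2S,3S,4S)-3,4-bis(bromomethyl)cyclobutane-1,2-dicarboxylate (cis,trans,cis), via dibromo diacid 5 (not isolated)
Conditions: HBr (33% in AcOH, 8 equiv), 70 °C, 6 h; evaporate; MeOH, rt → 40 °C, 16 h
Reagents that add atoms: hydrogen bromide, Br; methanol, CO
Why: SN2 opening of each protonated lactone by bromide at the primary CH2–O carbon, then Fischer esterification; the stereocentres are untouched (descriptors change only because Br outranks O).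

Step 4
Reactants: 6 dimethyl (1S,2S,3S,4S)-3,4-bis(bromomethyl)cyclobutane-1,2-dicarboxylate
Product: 7 dimethyl (1R,2R,3R,4R)-3,4-bis(azidomethyl)cyclobutane-1,2-dicarboxylate (cis,trans,cis)
Conditions: NaN3 (3 equiv), DMF, 55 °C, 12 h
Reagents that add atoms: sodium azide, [Na+].[N-]=[N+]=[N-]
Why: SN2 displacement of primary bromide by azide, done before any base treatment so that no ester enolate can close onto CH2Br; the stereocentres are untouched.

Step 5
Reactants: 7 dimethyl (1R,2R,3R,4R)-3,4-bis(azidomethyl)cyclobutane-1,2-dicarboxylate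
Product: 8 dimethyl (1S,2S,3R,4R)-3,4-bis(azidomethyl)cyclobutane-1,2-dicarboxylate (all-trans)
Conditions: NaOMe (0.5 equiv), MeOH, 60 °C, 8 h; AcOH quench
Reagents that add atoms: none
Why: Thermodynamic epimerisation through the ester enolates: only the two ester-bearing carbons can invert and each moves trans to its azidomethyl neighbour, so the all-trans isomer results while the two azidomethyl carbons set in step 1 carry the absolute configuration.

Step 6
Reactants: 8 dimethyl (1S,2S,3R,4R)-3,4-bis(azidomethyl)cyclobutane-1,2-dicarboxylate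
Product: 9 (1S,2S,3R,4R)-3,4-bis(azidomethyl)cyclobutane-1,2-dicarboxylic acid
Conditions: LiOH (4 equiv), THF/H2O 3:1, rt, 6 h; HCl to pH 2
Reagents that add atoms: lithium hydroxide, [Li+].[OH-]
Why: Ester saponification; the α-centres are already in the thermodynamic all-trans arrangement, so base cannot erode them.

Step 7
Reactants: 9 (1S,2S,3R,4R)-3,4-bis(azidomethyl)cyclobutane-1,2-dicarboxylic acid
Product: 10 (1S,2S,3R,4R)-3,4-bis(azidomethyl)cyclobutane-1,2-dicarbonyl dichloride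
Conditions: (COCl)2 (3 equiv), DMF (cat.), CH2Cl2, 0 °C → rt, 2 h; evaporate, use crude
Reagents that add atoms: oxalyl chloride, O=C(Cl)C(Cl)=O
Why: Acid chloride formation through the Vilsmeier-type chloroiminium activator; the trans diacid cannot close to a cyclic anhydride.

Step 8
Reactants: 10 (1S,2S,3R,4R)-3,4-bis(azidomethyl)cyclobutane-1,2-dicarbonyl dichloride; 11 tert-butyl N-(diphenylmethylene)glycinate
Product: 13 di-tert-butyl 3,3'-[(1S,2S,3R,4R)-3,4-bis(azidomethyl)cyclobutane-1,2-diyl]bis(2-amino-3-oxopropanoate) dihydrochloride, via bis(C-acyl imine) 12 (not isolated)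
Conditions: 11 (4.4 equiv), KOtBu (4.4 equiv), THF, −78 °C, 30 min; add 10 in THF over 30 min, −78 °C, 1 h; then 1 M HCl (aq)/THF, 0 °C → rt, 3 h; Et2O wash (surplus 11 ends as water-soluble glycine ester, removed at 18)
Reagents that add atoms: hydrogen chloride, Cl
Why: Intermolecular crossed Claisen condensation (C-acylation of the glycine ester enolate by each acyl chloride) forms the two key C–C bonds, and mild acid then hydrolyses the imines; the new α-carbons are unassigned and are destroyed in step 9, and the ring carbons stay in the thermodynamic all-trans arrangement.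

Step 9
Reactants: 13 bis(α-amino-β-keto tert-butyl ester) dihydrochloride
Product: 15 1,1'-[(1S,2S,3R,4R)-3,4-bis(azidomethyl)cyclobutane-1,2-diyl]bis(2-aminoethan-1-one) dihydrochloride, via bis(β-keto acid) 14 (not isolated)
Conditions: 4 M HCl in dioxane, rt, 2 h, then 50 °C, 2 h; evaporate
Reagents that add atoms: none
Why: Acidolysis of the tert-butyl esters followed by β-keto acid decarboxylation; the amines stay protonated so the α-aminoketones cannot self-condense, and acid keeps the ring centres all-trans.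

Step 10
Reactants: 15 bis(α-aminoketone) dihydrochloride; 16 cyanamide
Product: 18 5,5'-[(1S,2S,3R,4R)-3,4-bis(azidomethyl)cyclobutane-1,2-diyl]bis(1H-imidazol-2-amine) dihydrochloride, via bis(guanidinomethyl ketone) 17 (not isolated)
Conditions: 16 (10 equiv), H2O, pH 4.5, 95 °C, 3 h; pH 10, n-BuOH extraction; HCl
Reagents that add atoms: none
Why: α-Aminoketone–cyanamide 2-aminoimidazole synthesis (amine adds to the nitrile, and the resulting guanidine cyclodehydrates onto the ketone); no stereocentre is involved.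

Step 11
Reactants: 18 bis(2-aminoimidazole) diazide dihydrochloride
Product: 19 5,5'-[(1S,2S,3R,4R)-3,4-bis(aminomethyl)cyclobutane-1,2-diyl]bis(1H-imidazol-2-amine) dihydrochloride
Conditions: H2 (1 atm), Pd/C (10% Pd), MeOH, rt, 4 h
Reagents that add atoms: none
Why: Catalytic hydrogenation of the alkyl azides to primary amines; the aminoimidazolium rings are inert under these conditions.

Step 12
Reactants: 19 diamine dihydrochloride; 20 2,2,2-trichloro-1-(1H-pyrrol-2-yl)ethan-1-one
Product: 21 N,N'-{[(1R,2R,3S,4S)-3,4-bis(2-amino-1H-imidazol-5-yl)cyclobutane-1,2-diyl]bis(methylene)}bis(1H-pyrrole-2-carboxamide)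
Conditions: 20 (2.1 equiv), Na2CO3 (2 equiv), DMF, rt, 16 h; reverse-phase chromatography; NH3/MeOH to free the base
Reagents that add atoms: none
Why: Amide formation by haloform-type acyl transfer from the trichloromethyl ketone; the primary alkylamines are far more nucleophilic than the 2-aminoimidazole nitrogens, so only the two arms are acylated.

## Compound list

1 | cis,trans,cis-cyclobutane-1,2,3,4-tetracarboxylic dianhydride | O=C2[C@@H]1[C@H](C(=O)O2)[C@@H](C(=O)OC3=O)[C@H]13 | starting material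
2 | (1R,2R,3R,4R)-3,4-bis(methoxycarbonyl)cyclobutane-1,2-dicarboxylic acid | COC(=O)[C@@H]1[C@H](C(=O)O)[C@@H](C(=O)O)[C@H]1C(=O)OC | intermediate
3 | dimethyl (1R,2R,3R,4R)-3,4-bis(hydroxymethyl)cyclobutane-1,2-dicarboxylate | COC(=O)[C@@H]1[C@H](CO)[C@@H](CO)[C@H]1C(=O)OC | intermediate
4 | (1R,2R,6R,7R)-4,9-dioxatricyclo[5.3.0.0^2,6]decane-3,10-dione | O=C2[C@@H]1[C@H](CO2)[C@@H](COC3=O)[C@H]13 | intermediate
5 | (1S,2S,3S,4S)-3,4-bis(bromomethyl)cyclobutane-1,2-dicarboxylic acid | OC(=O)[C@@H]1[C@H](CBr)[C@@H](CBr)[C@H]1C(=O)O | intermediate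
6 | dimethyl (1S,2S,3S,4S)-3,4-bis(bromomethyl)cyclobutane-1,2-dicarboxylate | COC(=O)[C@@H]1[C@H](CBr)[C@@H](CBr)[C@H]1C(=O)OC | intermediate
7 | dimethyl (1R,2R,3R,4R)-3,4-bis(azidomethyl)cyclobutane-1,2-dicarboxylate | COC(=O)[C@@H]1[C@H](CN=[N+]=[N-])[C@@H](CN=[N+]=[N-])[C@H]1C(=O)OC | intermediate
8 | dimethyl (1S,2S,3R,4R)-3,4-bis(azidomethyl)cyclobutane-1,2-dicarboxylate | COC(=O)[C@H]1[C@H](CN=[N+]=[N-])[C@@H](CN=[N+]=[N-])[C@@H]1C(=O)OC | intermediate
9 | (1S,2S,3R,4R)-3,4-bis(azidomethyl)cyclobutane-1,2-dicarboxylic acid | OC(=O)[C@H]1[C@H](CN=[N+]=[N-])[C@@H](CN=[N+]=[N-])[C@@H]1C(=O)O | intermediate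
10 | (1S,2S,3R,4R)-3,4-bis(azidomethyl)cyclobutane-1,2-dicarbonyl dichloride | ClC(=O)[C@H]1[C@H](CN=[N+]=[N-])[C@@H](CN=[N+]=[N-])[C@@H]1C(=O)Cl | intermediate
11 | tert-butyl N-(diphenylmethylene)glycinate | CC(C)(C)OC(=O)CN=C(c1ccccc1)c1ccccc1 | starting material
12 | di-tert-butyl 3,3'-[(1S,2S,3R,4R)-3,4-bis(azidomethyl)cyclobutane-1,2-diyl]bis[2-(diphenylmethyleneamino)-3-oxopropanoate] | CC(C)(C)OC(=O)C(N=C(c2ccccc2)c2ccccc2)C(=O)[C@H]1[C@H](CN=[N+]=[N-])[C@@H](CN=[N+]=[N-])[C@@H]1C(=O)C(N=C(c1ccccc1)c1ccccc1)C(=O)OC(C)(C)C | intermediate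
13 | di-tert-butyl 3,3'-[(1S,2S,3R,4R)-3,4-bis(azidomethyl)cyclobutane-1,2-diyl]bis(2-amino-3-oxopropanoate) dihydrochloride | CC(C)(C)OC(=O)C(N)C(=O)[C@H]1[C@H](CN=[N+]=[N-])[C@@H](CN=[N+]=[N-])[C@@H]1C(=O)C(N)C(=O)OC(C)(C)C.Cl.Cl | intermediate
14 | 3,3'-[(1S,2S,3R,4R)-3,4-bis(azidomethyl)cyclobutane-1,2-diyl]bis(2-amino-3-oxopropanoic acid) dihydrochloride | OC(=O)C(N)C(=O)[C@H]1[C@H](CN=[N+]=[N-])[C@@H](CN=[N+]=[N-])[C@@H]1C(=O)C(N)C(=O)O.Cl.Cl | intermediate
15 | 1,1'-[(1S,2S,3R,4R)-3,4-bis(azidomethyl)cyclobutane-1,2-diyl]bis(2-aminoethan-1-one) dihydrochloride | NCC(=O)[C@H]1[C@H](CN=[N+]=[N-])[C@@H](CN=[N+]=[N-])[C@@H]1C(=O)CN.Cl.Cl | intermediate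
16 | cyanamide | NC#N | starting material
17 | 1,1'-[(1S,2S,3R,4R)-3,4-bis(azidomethyl)cyclobutane-1,2-diyl]bis(2-guanidinoethan-1-one) dihydrochloride | NC(=N)NCC(=O)[C@H]1[C@H](CN=[N+]=[N-])[C@@H](CN=[N+]=[N-])[C@@H]1C(=O)CNC(N)=N.Cl.Cl | intermediate
18 | 5,5'-[(1S,2S,3R,4R)-3,4-bis(azidomethyl)cyclobutane-1,2-diyl]bis(1H-imidazol-2-amine) dihydrochloride | Nc1ncc([C@H]2[C@H](CN=[N+]=[N-])[C@@H](CN=[N+]=[N-])[C@@H]2c2cnc(N)[nH]2)[nH]1.Cl.Cl | intermediate
19 | 5,5'-[(1S,2S,3R,4R)-3,4-bis(aminomethyl)cyclobutane-1,2-diyl]bis(1H-imidazol-2-amine) dihydrochloride | Nc1ncc([C@H]2[C@H](CN)[C@@H](CN)[C@@H]2c2cnc(N)[nH]2)[nH]1.Cl.Cl | intermediate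
20 | 2,2,2-trichloro-1-(1H-pyrrol-2-yl)ethan-1-one | O=C(c1ccc[nH]1)C(Cl)(Cl)Cl | starting material
21 | N,N'-{[(1R,2R,3S,4S)-3,4-bis(2-amino-1H-imidazol-5-yl)cyclobutane-1,2-diyl]bis(methylene)}bis(1H-pyrrole-2-carboxamide) | Nc1ncc([C@H]2[C@H](CNC(=O)c3ccc[nH]3)[C@@H](CNC(=O)c3ccc[nH]3)[C@@H]2c2cnc(N)[nH]2)[nH]1 | target

## Totals and risks

Total step count: 12. Longest linear sequence: 12 steps (1 → 21).

Steps most likely to fail:

Step 1 (1 is poorly soluble, and the sense and level of selectivity on a dianhydride are unproven). The fallback sets out from 1 and comes back at 4. Compound 1 is esterified (MeOH, cat. H2SO4, reflux) to tetramethyl cis,trans,cis-cyclobutane-1,2,3,4-tetracarboxylate F1. Pig liver esterase (pH 7 phosphate buffer, 25 °C, pH-stat) hydrolyses one ester of each cis pair and, by analogy with dimethyl cis-cyclobutane-1,2-dicarboxylate, should give the mirror-image hemiester (1S,2S,3S,4S)-3,4-bis(methoxycarbonyl)cyclobutane-1,2-dicarboxylic acid F2. LiEt3BH (THF, 0 °C) then reduces the esters and leaves the carboxylates, giving (1R,2R,3R,4R)-3,4-bis(hydroxymethyl)cyclobutane-1,2-dicarboxylic acid F3, which lactonises on acidification (2 M HCl) to 4. Because either the acids (BH3) or the esters (LiEt3BH) can be reduced, both hemiester enantiomers converge on 4; if the enzyme gave 2 itself, it would simply enter step 2.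

Step 3 (the cis bromo acid or ester can close back to the lactone, so the opening may stall). The fallback sets out from 2 and comes back at 8. Compound 2 is first epimerised at its two ester-bearing carbons (NaOMe, MeOH, 60 °C; the carboxylate-bearing carbons do not invert) to the all-trans (1R,2R,3S,4S)-3,4-bis(methoxycarbonyl)cyclobutane-1,2-dicarboxylic acid F4. BH3·SMe2 (THF) reduces the acids to dimethyl (1S,2S,3R,4R)-3,4-bis(hydroxymethyl)cyclobutane-1,2-dicarboxylate F5, whose trans hydroxy esters cannot form γ-lactones. MsCl/Et3N (CH2Cl2, 0 °C) gives dimethyl (1S,2S,3R,4R)-3,4-bis[(methanesulfonyloxy)methyl]cyclobutane-1,2-dicarboxylate F6, and NaN3 in DMF gives 8.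

Step 8 (two-fold C-acylation; O-acylation, ketene formation or proton transfer may cut the yield). The fallback sets out from 8 and comes back at 15, using an ester–ester Claisen condensation and introducing nitrogen afterwards. Compound 8 is treated with LiCH2CO2tBu (from tBuOAc and LiN(iPr)2, 5 equiv, THF, −78 → −30 °C) to give di-tert-butyl 3,3'-[(1S,2S,3R,4R)-3,4-bis(azidomethyl)cyclobutane-1,2-diyl]bis(3-oxopropanoate) F7. TFA/CH2Cl2 cleaves the esters to 3,3'-[(1S,2S,3R,4R)-3,4-bis(azidomethyl)cyclobutane-1,2-diyl]bis(3-oxopropanoic acid) F8, which loses CO2 at 50 °C to give 1,1'-[(1S,2S,3R,4R)-3,4-bis(azidomethyl)cyclobutane-1,2-diyl]bis(ethan-1-one) F9. BnNMe3ICl2 (ClCH2CH2Cl/MeOH, 70 °C) chlorinates the methyl groups to 1,1'-[(1S,2S,3R,4R)-3,4-bis(azidomethyl)cyclobutane-1,2-diyl]bis(2-chloroethan-1-one) F10. NaN(CHO)2 (MeCN, 40 °C) gives N,N'-{[(1S,2S,3R,4R)-3,4-bis(azidomethyl)cyclobutane-1,2-diyl]bis(2-oxoethane-2,1-diyl)}bis(N-formylformamide) F11, and HCl in MeOH removes the formyl groups to give 15.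

## Further compounds

F1 | step 1 | tetramethyl cis,trans,cis-cyclobutane-1,2,3,4-tetracarboxylate | COC(=O)[C@@H]1[C@H](C(=O)OC)[C@@H](C(=O)OC)[C@H]1C(=O)OC
F2 | step 1 | (1S,2S,3S,4S)-3,4-bis(methoxycarbonyl)cyclobutane-1,2-dicarboxylic acid | OC(=O)[C@@H]1[C@H](C(=O)OC)[C@@H](C(=O)OC)[C@H]1C(=O)O
F3 | step 1 | (1R,2R,3R,4R)-3,4-bis(hydroxymethyl)cyclobutane-1,2-dicarboxylic acid | OC(=O)[C@@H]1[C@H](CO)[C@@H](CO)[C@H]1C(=O)O
F4 | step 3 | (1R,2R,3S,4S)-3,4-bis(methoxycarbonyl)cyclobutane-1,2-dicarboxylic acid | COC(=O)[C@H]1[C@H](C(=O)O)[C@@H](C(=O)O)[C@@H]1C(=O)OC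
F5 | step 3 | dimethyl (1S,2S,3R,4R)-3,4-bis(hydroxymethyl)cyclobutane-1,2-dicarboxylate | COC(=O)[C@H]1[C@H](CO)[C@@H](CO)[C@@H]1C(=O)OC
F6 | step 3 | dimethyl (1S,2S,3R,4R)-3,4-bis[(methanesulfonyloxy)methyl]cyclobutane-1,2-dicarboxylate | COC(=O)[C@H]1[C@H](COS(C)(=O)=O)[C@@H](COS(C)(=O)=O)[C@@H]1C(=O)OC
F7 | step 8 | di-tert-butyl 3,3'-[(1S,2S,3R,4R)-3,4-bis(azidomethyl)cyclobutane-1,2-diyl]bis(3-oxopropanoate) | CC(C)(C)OC(=O)CC(=O)[C@H]1[C@H](CN=[N+]=[N-])[C@@H](CN=[N+]=[N-])[C@@H]1C(=O)CC(=O)OC(C)(C)C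
F8 | step 8 | 3,3'-[(1S,2S,3R,4R)-3,4-bis(azidomethyl)cyclobutane-1,2-diyl]bis(3-oxopropanoic acid) | OC(=O)CC(=O)[C@H]1[C@H](CN=[N+]=[N-])[C@@H](CN=[N+]=[N-])[C@@H]1C(=O)CC(=O)O
F9 | step 8 | 1,1'-[(1S,2S,3R,4R)-3,4-bis(azidomethyl)cyclobutane-1,2-diyl]bis(ethan-1-one) | CC(=O)[C@H]1[C@H](CN=[N+]=[N-])[C@@H](CN=[N+]=[N-])[C@@H]1C(C)=O
F10 | step 8 | 1,1'-[(1S,2S,3R,4R)-3,4-bis(azidomethyl)cyclobutane-1,2-diyl]bis(2-chloroethan-1-one) | ClCC(=O)[C@H]1[C@H](CN=[N+]=[N-])[C@@H](CN=[N+]=[N-])[C@@H]1C(=O)CCl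
F11 | step 8 | N,N'-{[(1S,2S,3R,4R)-3,4-bis(azidomethyl)cyclobutane-1,2-diyl]bis(2-oxoethane-2,1-diyl)}bis(N-formylformamide) | O=CN(C=O)CC(=O)[C@H]1[C@H](CN=[N+]=[N-])[C@@H](CN=[N+]=[N-])[C@@H]1C(=O)CN(C=O)C=O
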